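C1 is the furanone C–O carbon, C2 the furanone CH, C3 the ketone, C4 the quaternary carbon (C15 methyl). C5=C6 is the ylidene, C7=C11 the butenolide alkene, C12 the lactone C=O, C13 the CH2OH, C8 the carbinol, C9 the CH2, C10 the CHMe (C14). O1 is the furanone oxygen and O8 the oxygen on C8 (germacrane numbering).
Retrosynthesis: cut the C8 ester (with inversion) and the silyl ethers. Then cut C2–C3 and O1–C4 together, which removes the furanone ring, the oxygen bridge and the ten-membered carbocycle at once and leaves a methyl ketone arm on a seven-membered C8–O8–C3 lactone. Then cut the lactone C–O bond, C4=C5 (olefination), C8–C9 (Stetter) and C5–C6 (formylation), back to furan-3,4-diyldimethanol.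
Enabling features: C3 and C8 stand 1,6 across the ten-membered ring, so C3 can be parked on O8 as a lactone ring that is absent from the target and handed to C2 through a bridged hemiketal. The C5=C6–O enol lactone is a hidden C6 ketone, so in the 6-methoxybutenolide form C4 is the SN2' terminus of C4=C5–C6–O.
Forward order of rings: furan (bought), gamma-lactone (temporary, carries C8 and C10), seven-membered lactone, butenolide (furan photooxygenation). The ten-membered ring and the furanone then form in the key step, and the butenolide recloses as the ylidene in the same flask.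
Stereochemistry: (8R) from Noyori transfer hydrogenation, (10S) from anti alkylation of the gamma-lactone enolate, (4S) relayed from C8 in the key step, and C8 turned to (S) by the Mitsunobu esterification. Z-C4=C5 comes from a diaryl phosphonate olefination, the E side chain from a Horner–Wadsworth–Emmons reaction, and the C5=C6 geometry is enforced by the ring.

Key step: step 13

Remark: 20 is expected as a mixture of C6 epimers and is drawn without configuration at C6, because C6 becomes planar again in step 13. Compound 16 is drawn as the open hydroxy ketone although it will equilibrate with its cyclic hemiketal.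

Step 1
Reactants: 1 furan-3,4-diyldimethanol
Product: 2 [4-(tert-butyldiphenylsilyloxymethyl)furan-3-yl]methanol
Conditions: NaH (1.0 equiv), THF, 0 °C; TBDPSCl (1.0 equiv), 23 °C
Reagents that add atoms: tert-butyl(chloro)diphenylsilane Cl[Si](c1ccccc1)(c1ccccc1)C(C)(C)C
Why: O-silylation of the sparingly soluble monosodium alkoxide of a symmetric diol should stop after one hydroxyl group and so tells the future C13 arm from the future C8 arm.

Step 2
Reactants: 2 [4-(tert-butyldiphenylsilyloxymethyl)furan-3-yl]methanol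
Product: 3 4-(tert-butyldiphenylsilyloxymethyl)furan-3-carbaldehyde
Conditions: MnO2, CH2Cl2, 23 °C
Reagents that add atoms: none
Why: Heterogeneous MnO2 oxidation of a furylmethanol (benzylic-type alcohol oxidation) should stop at the aldehyde and leave the silyl ether untouched.

Step 3
Reactants: 3 4-(tert-butyldiphenylsilyloxymethyl)furan-3-carbaldehyde
Product: 5 4-(tert-butyldiphenylsilyloxymethyl)furan-2,3-dicarbaldehyde, via lithium amino alkoxide 4 (not isolated)
Conditions: MeNHCH2CH2NMe2, nBuLi, THF, −20 °C; 3; nBuLi (2 equiv), −20 °C; DMF, −78 to 0 °C; aq HCl, 0 °C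
Reagents that add atoms: N,N-dimethylformamide CN(C)C=O; N,N,N'-trimethylethylenediamine CNCCN(C)C (held only in 4); n-butyllithium [Li]CCCC (lithium held only in 4)
Why: Directed ortho-metalation, in which the lithium alpha-amino alkoxide 4 masks the aldehyde and its diamine arm guides nBuLi to the neighbouring furan 2-position (C6) rather than to the remote 5-position (C12), so that DMF delivers C5 where it is needed.

Step 4
Reactants: 6 diphenyl phosphite; 7 tert-butyl 2-bromopropanoate
Product: 8 tert-butyl 2-(diphenoxyphosphoryl)propanoate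
Conditions: NaH, THF, 0 to 23 °C
Reagents that add atoms: none
Why: Michaelis–Becker reaction, in which sodium diphenyl phosphite displaces the secondary bromide (SN2) to give the diaryl phosphonate that makes the next olefination Z-selective.

Step 5
Reactants: 5 4-(tert-butyldiphenylsilyloxymethyl)furan-2,3-dicarbaldehyde; 8 tert-butyl 2-(diphenoxyphosphoryl)propanoate
Product: 9 tert-butyl (Z)-3-[4-(tert-butyldiphenylsilyloxymethyl)-3-formylfuran-2-yl]-2-methylprop-2-enoate
Conditions: 8 (1.0 equiv), NaH, THF, −78 to 0 °C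
Reagents that add atoms: none
Why: Z-selective Horner–Wadsworth–Emmons olefination with a diaryl phosphonate, in which fast irreversible collapse of the first adduct gives the Z-enoate and the 2-formyl group with one flanking substituent should react before the doubly flanked 3-formyl group.

Step 6
Reactants: 9 tert-butyl (Z)-3-[4-(tert-butyldiphenylsilyloxymethyl)-3-formylfuran-2-yl]-2-methylprop-2-enoate; 10 methyl acrylate
Product: 11 tert-butyl (Z)-3-[4-(tert-butyldiphenylsilyloxymethyl)-3-(4-methoxy-4-oxobutanoyl)furan-2-yl]-2-methylprop-2-enoate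
Conditions: 3-benzyl-5-(2-hydroxyethyl)-4-methylthiazolium chloride (20 mol %), Et3N, 1,4-dioxane, 70 °C
Reagents that add atoms: none
Why: Stetter reaction, in which the thiazolylidene turns the remaining aldehyde (C8) into an acyl anion equivalent that adds 1,4 to methyl acrylate and forms C8–C9, while the trisubstituted Z-enoate is too hindered to act as acceptor.

Step 7
Reactants: 11 tert-butyl (Z)-3-[4-(tert-butyldiphenylsilyloxymethyl)-3-(4-methoxy-4-oxobutanoyl)furan-2-yl]-2-methylprop-2-enoate
Product: 13 tert-butyl (Z)-3-{4-(tert-butyldiphenylsilyloxymethyl)-3-[(2R)-5-oxooxolan-2-yl]furan-2-yl}-2-methylprop-2-enoate, via hydroxy ester 12 (not isolated)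
Conditions: RuCl(p-cymene)[(R,R)-TsNCH(Ph)CH(Ph)NH2] (1 mol %), HCO2H/Et3N azeotrope, 30 °C; 4-MeC6H4SO3H·H2O (cat.), CH2Cl2, 23 °C
Reagents that add atoms: none
Why: Noyori asymmetric transfer hydrogenation of a heteroaryl alkyl ketone, in which the (R,R)-catalyst delivers hydride to one carbonyl face through the CH–pi contact of its arene with the furan and should set (8R), followed by acid-catalysed gamma-lactonisation.

Step 8
Reactants: 13 tert-butyl (Z)-3-{4-(tert-butyldiphenylsilyloxymethyl)-3-[(2R)-5-oxooxolan-2-yl]furan-2-yl}-2-methylprop-2-enoate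
Product: 14 tert-butyl (Z)-3-{4-(tert-butyldiphenylsilyloxymethyl)-3-[(2R,4S)-4-methyl-5-oxooxolan-2-yl]furan-2-yl}-2-methylprop-2-enoate
Conditions: LiN(iPr)2, THF, −78 °C; MeI
Reagents that add atoms: iodomethane CI
Why: Alkylation of a gamma-substituted butyrolactone lithium enolate, in which MeI approaches the face anti to the C8 furyl group and should give the trans lactone with (10S).

Step 9
Reactants: 14 tert-butyl (Z)-3-{4-(tert-butyldiphenylsilyloxymethyl)-3-[(2R,4S)-4-methyl-5-oxooxolan-2-yl]furan-2-yl}-2-methylprop-2-enoate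
Product: 15 (Z)-3-{4-(tert-butyldiphenylsilyloxymethyl)-3-[(2R,4S)-4-methyl-5-oxooxolan-2-yl]furan-2-yl}-2-methylprop-2-enoic acid
Conditions: CF3CO2H, CH2Cl2, 0 °C
Reagents that add atoms: none
Why: Acidolysis of the tert-butyl ester (E1 loss of the tert-butyl cation) frees the C3 acid while the lactone and the robust TBDPS ether stay intact, so that no free C8 hydroxyl ever meets the enoate under base.

Step 10
Reactants: 15 (Z)-3-{4-(tert-butyldiphenylsilyloxymethyl)-3-[(2R,4S)-4-methyl-5-oxooxolan-2-yl]furan-2-yl}-2-methylprop-2-enoic acid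
Product: 16 (Z)-3-{4-(tert-butyldiphenylsilyloxymethyl)-3-[(1R,3S)-1-hydroxy-3-methyl-4-oxopentyl]furan-2-yl}-2-methylprop-2-enoic acid
Conditions: MeLi (2.2 equiv), THF, −78 °C; AcOH
Reagents that add atoms: methyllithium [Li]C
Why: Addition of an organolithium to a lactone, in which the first MeLi shields C3 as its lithium carboxylate and the second adds to C1, where the lithium hemiketal persists at low temperature and prevents a second addition, so that C2 arrives as the methyl ketone and C10 is not enolised.

Step 11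
Reactants: 16 (Z)-3-{4-(tert-butyldiphenylsilyloxymethyl)-3-[(1R,3S)-1-hydroxy-3-methyl-4-oxopentyl]furan-2-yl}-2-methylprop-2-enoic acid
Product: 18 (8R,10S)-furan-fused seven-membered C8–O8–C3 lactone, via mixed anhydride 17 (not isolated)
Conditions: 2,4,6-Cl3C6H2COCl, Et3N, THF, 23 °C; 4-(dimethylamino)pyridine, toluene (2 mM), 40 °C
Reagents that add atoms: 2,4,6-trichlorobenzoyl chloride O=C(Cl)c1c(Cl)cc(Cl)cc1Cl (held only in 17)
Why: Yamaguchi lactonisation (7-exo-trig acyl transfer to O8), favoured by the Z-alkene and the furan that hold C3 and O8 on the same side, builds the temporary seven-membered ring with retention at C8.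

Step 12
Reactants: 18 (8R,10S)-furan-fused seven-membered C8–O8–C3 lactone
Product: 20 (8R,10S)-6-methoxybutenolide fused to the seven-membered lactone, via methoxy hydroperoxide 19 (not isolated)
Conditions: O2, 5,10,15,20-tetraphenylporphyrin (cat.), visible light, CH2Cl2/MeOH, −78 °C; Ac2O, pyridine, 0 °C
Reagents that add atoms: dioxygen O=O; methanol CO
Why: Furan photooxygenation, in which singlet oxygen adds across C6 and C12, methanol takes the more substituted C6 to give hydroperoxide 19 and Ac2O with pyridine dehydrates the secondary C12 hydroperoxide to the lactone carbonyl, a known way from 2-substituted furans to gamma-ketal butenolides.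

Step 13
Reactants: 20 (8R,10S)-6-methoxybutenolide fused to the seven-membered lactone
Product: 24 (4S,8R,10S)-8-hydroxy-13-(tert-butyldiphenylsilyloxy)-3-oxo-1,4-epoxygermacra-1,5E,7(11)-trien-6,12-olide, via bridged hemiketal alkoxide 21 (not isolated), via ten-membered diketonate 22 (not isolated), via enol ether carboxylate 23 (not isolated)
Conditions: KN(SiMe3)2 (1.2 equiv), THF (5 mM), −78 to 23 °C; CF3CO2H (5 equiv), 23 °C
Reagents that add atoms: potassium bis(trimethylsilyl)amide [K+].C[Si](C)(C)[N-][Si](C)(C)C (potassium held only in 21 to 23)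
Why: Proposed new method: KN(SiMe3)2 removes a proton from the C2 methyl group, the enolate carbon adds to the lactone carbonyl C3 (7-exo-trig) to give the 11-oxabicyclo[4.4.1]undecane hemiketal alkoxide 21, and cleavage of its C3–O8 bridge bond fragments the bicycle to the ten-membered diketonate 22 (C2–C3 made, the carbocycle unfolded from the seven-membered ring rather than closed end to end); the enolate oxygen on C1 then attacks C4 of the C4=C5–C6(OMe)–O allyl system (5-exo-trig, SN2') and expels the C12 carboxylate to give 23 (O1–C4 made), whose acid adds back to the protonated enol ether at C6 (5-exo-trig) and loses methanol to give the C5=C6 ylidene butenolide. The closest known reaction types are the Baker–Venkataraman O-to-C acyl migration, the ring expansion of lactones through bicyclic hemiketals and the closure of 3(2H)-furanones by O-alkylation of 1,3-diketones that carry an alpha' leaving group, and their union in one medium-ring-forming cascade is what is new. The sequence runs downhill in basicity (ketone enolate, alkoxide, diketonate, carboxylate), which should pull the strained ring through. C4 is the only new stereocenter: in 21 the C4–C7 bridge and the C2–C1–C10–C9 bridge are folded away from the O8 bridge, so after fragmentation O1 can reach only the face of C4=C5 that looks into this fold, anti to O8, and (8R) is thus relayed to (4S) whichever C6 epimer of 20 reacts, since C6 becomes planar. Chemoselectivity rests on geometry: C3 is the only carbonyl within a seven-membered reach of C2, C12 lies trans to C8 across C7=C11, C6 is masked as a ketal so that no aldol can compete, the hindered amide should take the methyl proton faster than H-10 or H-8, and C-alkylation of the diketonate at C4 would need a three-membered ring.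

Step 14
Reactants: 25 1-(tert-butyldimethylsilyloxy)propan-2-one; 26 triethyl phosphonoacetate
Product: 27 ethyl (E)-4-(tert-butyldimethylsilyloxy)-3-methylbut-2-enoate
Conditions: NaH, THF, 0 to 23 °C
Reagents that add atoms: none
Why: Horner–Wadsworth–Emmons olefination of a methyl ketone, in which the larger CH2OTBS group should end up trans to the ester and give the E-enoate.

Step 15
Reactants: 27 ethyl (E)-4-(tert-butyldimethylsilyloxy)-3-methylbut-2-enoate
Product: 28 (E)-4-(tert-butyldimethylsilyloxy)-3-methylbut-2-enoic acid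
Conditions: LiOH, THF/H2O, 23 °C; aq HCl to pH 4, 0 °C
Reagents that add atoms: lithium hydroxide [Li+].[OH-]
Why: Saponification of the ethyl ester with LiOH leaves the primary TBS ether and the alkene geometry untouched.

Step 16
Reactants: 24 (4S,8R,10S)-8-hydroxy-13-(tert-butyldiphenylsilyloxy)-3-oxo-1,4-epoxygermacra-1,5E,7(11)-trien-6,12-olide; 28 (E)-4-(tert-butyldimethylsilyloxy)-3-methylbut-2-enoic acid
Product: 29 bis-silyl ether of the target with (4S,8S,10S) configuration
Conditions: PPh3, DIAD, toluene, 0 to 23 °C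
Reagents that add atoms: none
Why: Mitsunobu esterification, in which the carboxylate of 28 displaces the C8 oxyphosphonium ion by SN2 with inversion and so turns (8R) into the (8S) ester, while SN1 or SN2' escape is disfavoured because C8 adjoins the electron-poor C7=C11–C12=O system.

Step 17
Reactants: 29 bis-silyl ether of the target with (4S,8S,10S) configuration
Product: 30 CNP0288314.1
Conditions: HF·pyridine, THF/pyridine, 0 to 23 °C
Reagents that add atoms: none
Why: Fluoride-mediated cleavage of both silyl ethers under buffered acidic conditions avoids the basic media that could trigger loss of the C13 oxygen or opening of the esters.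

Compound list
1 | furan-3,4-diyldimethanol | OCc1cocc1CO | starting material
2 | [4-(tert-butyldiphenylsilyloxymethyl)furan-3-yl]methanol | OCc1cocc1CO[Si](c2ccccc2)(c3ccccc3)C(C)(C)C | intermediate
3 | 4-(tert-butyldiphenylsilyloxymethyl)furan-3-carbaldehyde | O=Cc1cocc1CO[Si](c2ccccc2)(c3ccccc3)C(C)(C)C | intermediate
4 | lithium alpha-amino alkoxide from 3 and LiN(Me)CH2CH2NMe2 | [Li+].[O-]C(N(C)CCN(C)C)c1cocc1CO[Si](c2ccccc2)(c3ccccc3)C(C)(C)C | intermediate
5 | 4-(tert-butyldiphenylsilyloxymethyl)furan-2,3-dicarbaldehyde | O=Cc1occ(CO[Si](c2ccccc2)(c3ccccc3)C(C)(C)C)c1C=O | intermediate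
6 | diphenyl phosphite | O=[PH](Oc1ccccc1)Oc1ccccc1 | starting material
7 | tert-butyl 2-bromopropanoate | CC(Br)C(=O)OC(C)(C)C | starting material
8 | tert-butyl 2-(diphenoxyphosphoryl)propanoate | CC(C(=O)OC(C)(C)C)P(=O)(Oc1ccccc1)Oc1ccccc1 | intermediate
9 | tert-butyl (Z)-3-[4-(tert-butyldiphenylsilyloxymethyl)-3-formylfuran-2-yl]-2-methylprop-2-enoate | CC(C)(C)OC(=O)/C(C)=C\c1occ(CO[Si](c2ccccc2)(c3ccccc3)C(C)(C)C)c1C=O | intermediate
10 | methyl acrylate | C=CC(=O)OC | starting material
11 | tert-butyl (Z)-3-[4-(tert-butyldiphenylsilyloxymethyl)-3-(4-methoxy-4-oxobutanoyl)furan-2-yl]-2-methylprop-2-enoate | CC(C)(C)OC(=O)/C(C)=C\c1occ(CO[Si](c2ccccc2)(c3ccccc3)C(C)(C)C)c1C(=O)CCC(=O)OC | intermediate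
12 | tert-butyl (Z)-3-{4-(tert-butyldiphenylsilyloxymethyl)-3-[(1R)-1-hydroxy-4-methoxy-4-oxobutyl]furan-2-yl}-2-methylprop-2-enoate | CC(C)(C)OC(=O)/C(C)=C\c1occ(CO[Si](c2ccccc2)(c3ccccc3)C(C)(C)C)c1[C@H](O)CCC(=O)OC | intermediate
13 | tert-butyl (Z)-3-{4-(tert-butyldiphenylsilyloxymethyl)-3-[(2R)-5-oxooxolan-2-yl]furan-2-yl}-2-methylprop-2-enoate | CC(C)(C)OC(=O)/C(C)=C\c1occ(CO[Si](c2ccccc2)(c3ccccc3)C(C)(C)C)c1[C@H]4CCC(=O)O4 | intermediate
14 | tert-butyl (Z)-3-{4-(tert-butyldiphenylsilyloxymethyl)-3-[(2R,4S)-4-methyl-5-oxooxolan-2-yl]furan-2-yl}-2-methylprop-2-enoate (trans lactone) | CC(C)(C)OC(=O)/C(C)=C\c1occ(CO[Si](c2ccccc2)(c3ccccc3)C(C)(C)C)c1[C@H]4C[C@H](C)C(=O)O4 | intermediate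
15 | (Z)-3-{4-(tert-butyldiphenylsilyloxymethyl)-3-[(2R,4S)-4-methyl-5-oxooxolan-2-yl]furan-2-yl}-2-methylprop-2-enoic acid | OC(=O)/C(C)=C\c1occ(CO[Si](c2ccccc2)(c3ccccc3)C(C)(C)C)c1[C@H]4C[C@H](C)C(=O)O4 | intermediate
16 | (Z)-3-{4-(tert-butyldiphenylsilyloxymethyl)-3-[(1R,3S)-1-hydroxy-3-methyl-4-oxopentyl]furan-2-yl}-2-methylprop-2-enoic acid | OC(=O)/C(C)=C\c1occ(CO[Si](c2ccccc2)(c3ccccc3)C(C)(C)C)c1[C@H](O)C[C@H](C)C(C)=O | intermediate
17 | mixed anhydride of 16 and 2,4,6-trichlorobenzoic acid | O=C(OC(=O)/C(C)=C\c1occ(CO[Si](c2ccccc2)(c3ccccc3)C(C)(C)C)c1[C@H](O)C[C@H](C)C(C)=O)c4c(Cl)cc(Cl)cc4Cl | intermediate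
18 | (8R,10S)-seven-membered lactone O8–C3(=O)–C4(CH3)=C5H–C6=C7–C8 fused at C6–C7 to the furan; C8 bears the (2S)-2-methyl-3-oxobutyl arm, C11 bears CH2OTBDPS | CC(=O)[C@@H](C)C[C@H]1OC(=O)C(C)=Cc2occ(CO[Si](c3ccccc3)(c4ccccc4)C(C)(C)C)c12 | intermediate
19 | 6-methoxy-12-hydroperoxy-6,12-dihydrofuran derived from 18 | CC(=O)[C@@H](C)C[C@H]1OC(=O)C(C)=CC2(OC)OC(OO)C(CO[Si](c3ccccc3)(c4ccccc4)C(C)(C)C)=C12 | intermediate
20 | (8R,10S)-6-methoxybutenolide (C6 ketal, C12 lactone carbonyl, C7=C11) fused at C6–C7 to the seven-membered C8–O8–C3 lactone; C6 epimers | CC(=O)[C@@H](C)C[C@H]1OC(=O)C(C)=CC2(OC)OC(=O)C(CO[Si](c3ccccc3)(c4ccccc4)C(C)(C)C)=C12 | intermediate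
21 | potassium salt of the bridged hemiketal (11-oxabicyclo[4.4.1]undecane core; bridgeheads C3 and C8; bridges O8, C4–C7 and C2–C1–C10–C9) | [K+].C[C@H]1C[C@H]2O[C@@]([O-])(CC1=O)C(C)=CC3(OC)OC(=O)C(CO[Si](c4ccccc4)(c5ccccc5)C(C)(C)C)=C23 | intermediate
22 | potassium (8R,10S)-ten-membered C1/C3 diketonate with free C8 hydroxyl, Z-C4=C5 and intact 6-methoxybutenolide | [K+].C[C@H]1C[C@@H](O)C2=C(CO[Si](c3ccccc3)(c4ccccc4)C(C)(C)C)C(=O)OC2(OC)/C=C(C)\C(=O)/C=C1\[O-] | intermediate
23 | potassium (4S,8R,10S)-C12 carboxylate of the 1,4-epoxy-3-oxo ten-membered ring with C5=C6(OMe) enol ether | [K+].C[C@H]1C[C@@H](O)/C(=C(\CO[Si](c3ccccc3)(c4ccccc4)C(C)(C)C)C(=O)[O-])/C(OC)=C\[C@]2(C)OC1=CC2=O | intermediate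
24 | (4S,8R,10S)-8-hydroxy-13-(tert-butyldiphenylsilyloxy)-3-oxo-1,4-epoxygermacra-1,5E,7(11)-trien-6,12-olide | O[C@@H]1C[C@H](C)C2=CC(=O)[C@](C)(/C=C3/OC(=O)C(CO[Si](c4ccccc4)(c5ccccc5)C(C)(C)C)=C31)O2 | intermediate
25 | 1-(tert-butyldimethylsilyloxy)propan-2-one | CC(=O)CO[Si](C)(C)C(C)(C)C | starting material
26 | triethyl phosphonoacetate | CCOC(=O)CP(=O)(OCC)OCC | starting material
27 | ethyl (E)-4-(tert-butyldimethylsilyloxy)-3-methylbut-2-enoate | C/C(=C\C(=O)OCC)CO[Si](C)(C)C(C)(C)C | intermediate
28 | (E)-4-(tert-butyldimethylsilyloxy)-3-methylbut-2-enoic acid | C/C(=C\C(=O)O)CO[Si](C)(C)C(C)(C)C | intermediate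
29 | (4S,8S,10S)-13-(tert-butyldiphenylsilyloxy)-8-[(E)-4-(tert-butyldimethylsilyloxy)-3-methylbut-2-enoyloxy]-3-oxo-1,4-epoxygermacra-1,5E,7(11)-trien-6,12-olide | C/C(=C\C(=O)O[C@H]1C[C@H](C)C2=CC(=O)[C@](C)(/C=C3/OC(=O)C(CO[Si](c4ccccc4)(c5ccccc5)C(C)(C)C)=C31)O2)CO[Si](C)(C)C(C)(C)C | intermediate
30 | CNP0288314.1, (4S,8S,10S)-13-hydroxy-8-[(E)-4-hydroxy-3-methylbut-2-enoyloxy]-3-oxo-1,4-epoxygermacra-1,5E,7(11)-trien-6,12-olide | C/C(=C\C(=O)O[C@H]1C[C@H](C)C2=CC(=O)[C@](C)(/C=C3/OC(=O)C(CO)=C31)O2)CO | target

Total step count: 17. Longest linear sequence: 14 steps (1 to 3, 5 to 13, 16, 17).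

Steps most likely to fail

Step 13. Several things could go wrong:
- The enolate or the amide base may attack the methoxybutenolide.
- The diketonate may fail to displace the carboxylate.
- The ring may refold before closure, so that facial selectivity at C4=C5 is lost.

The fallback splits the two bond formations and uses known reaction types. It sets out from 18. A Baker–Venkataraman-type O-to-C acyl migration with KN(SiMe3)2 is run at the furan stage, where no second electrophile is present, and should give the ten-membered furanophane diketone F1. Photooxygenation (O2, 5,10,15,20-tetraphenylporphyrin, light, CH2Cl2) followed by iPr2NEt (Kornblum–DeLaMare opening) should unveil the C4=C5–C6=O enone. The enol oxygen on C1 adds to it in a reversible transannular oxa-Michael reaction to give the hydroxybutenolide furanone F2. Acid-catalysed dehydration (camphorsulfonic acid, toluene, 80 °C) comes back to the route at 24.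

Step 16. The backside of C8 may be shielded by the folded macrocycle, so that elimination towards C9 or simple non-reaction takes over from displacement. The fallback inverts C8 by redox and sets out from 24:
- Dess–Martin oxidation should give the C8 ketone F3.
- Luche reduction (NaBH4, CeCl3·7H2O, MeOH, −78 °C), with hydride delivered from the exposed face, should give the (8S)-alcohol F4.
- Yamaguchi esterification with 28 proceeds with retention and comes back to the route at 29.

Step 12. Singlet oxygen may react sluggishly with the acceptor-substituted furan, or methanol may add at C12 instead of C6. The fallback replaces the cycloaddition by an ionic ring opening and sets out from 18: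
- NBS and NaHCO3 in aqueous acetone should give the Z-keto enal F5.
- Pinnick oxidation (NaClO2, NaH2PO4, 2-methylbut-2-ene) should give the gamma-hydroxybutenolide F6.
- Pseudo-ester formation (CH(OMe)3, MeOH, camphorsulfonic acid) comes back to the route at 20.

Further compounds
F1 | step 13 | (8R,10S)-ten-membered furanophane 1,3-diketone with free C8 hydroxyl and Z-C4=C5 | C[C@H]1C[C@@H](O)c2c(CO[Si](c3ccccc3)(c4ccccc4)C(C)(C)C)coc2/C=C(C)\C(=O)CC1=O
F2 | step 13 | (4S,8R,10S)-6-hydroxybutenolide furanone with C5H2 | C[C@H]1C[C@@H](O)C2=C(CO[Si](c3ccccc3)(c4ccccc4)C(C)(C)C)C(=O)OC2(O)C[C@]5(C)OC1=CC5=O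
F3 | step 16 | (4S,10S)-3,8-dioxo-13-(tert-butyldiphenylsilyloxy)-1,4-epoxygermacra-1,5E,7(11)-trien-6,12-olide | O=C1C[C@H](C)C2=CC(=O)[C@](C)(/C=C3/OC(=O)C(CO[Si](c4ccccc4)(c5ccccc5)C(C)(C)C)=C31)O2
F4 | step 16 | (4S,8S,10S)-8-hydroxy-13-(tert-butyldiphenylsilyloxy)-3-oxo-1,4-epoxygermacra-1,5E,7(11)-trien-6,12-olide | O[C@H]1C[C@H](C)C2=CC(=O)[C@](C)(/C=C3/OC(=O)C(CO[Si](c4ccccc4)(c5ccccc5)C(C)(C)C)=C31)O2
F5 | step 12 | (8R,10S)-seven-membered lactone with C6 ketone and Z-C7=C11 enal (C12 aldehyde) | CC(=O)[C@@H](C)C[C@H]1OC(=O)C(C)=CC(=O)/C1=C(\C=O)CO[Si](c2ccccc2)(c3ccccc3)C(C)(C)C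
F6 | step 12 | (8R,10S)-6-hydroxybutenolide fused to the seven-membered lactone | CC(=O)[C@@H](C)C[C@H]1OC(=O)C(C)=CC2(O)OC(=O)C(CO[Si](c3ccccc3)(c4ccccc4)C(C)(C)C)=C12
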